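**Plan**
- Retrosynthesis: the C1–OH is traced back to a C1–acetyl group (Baeyer–Villiger) and the C6–OMe to a free phenol. The benzene ring is then cut at C2–C3 and C1–C6.
- Enabling feature: ring atoms C3, C4, C5, C6 carry H, OMe, H, O, which is the pattern of a 1,1,3-trioxygenated buta-1,3-diene. C1 (masked as C–acetyl) and C2 (C–tricosyl) map onto the two sp carbons of an alkynyl methyl ketone.
- The ynone is cut at the C(O)–C(sp) bond (Weinreb amide) and at the propargylic C–C bond (C22 bromide plus a C3 propargyl anion).
- Forward: the chain is joined first (steps 1–3) and the diene is made (step 4). The only ring arises in step 5 by cycloaddition–aromatisation. O-methylation and the acetyl → acetoxy → hydroxyl exchange follow (steps 6–8).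
- Stereochemistry: the target has no stereocentre and no stereogenic double bond, so nothing has to be set. The sp3 acetal carbon of the cycloadduct is transient.

Key step: step 5

Remark: the target is achiral, so the single-enantiomer requirement is met trivially. Ring numbering used throughout: C1 (OH), C2 (tricosyl), C4 and C6 (OMe).

Step 1
Reactants: 1 1-(trimethylsilyl)propyne; 2 1-bromodocosane
Product: 4 trimethyl(pentacos-1-yn-1-yl)silane, via 3-lithio-1-(trimethylsilyl)propyne 3 (not isolated)
Conditions: n-BuLi, THF, −78 → −20 °C; then 2 (THF solution), DMPU, −78 °C → rt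
Reagents that add atoms: none
Why: Deprotonation of 1 gives a silyl-stabilised propargyl lithium that the primary bromide alkylates at the propargylic carbon by SN2 (propargyl anion alkylation), the bulky silyl group disfavouring reaction through the allenyl terminus.

Step 2
Reactants: 4 trimethyl(pentacos-1-yn-1-yl)silane
Product: 5 pentacos-1-yne
Conditions: K2CO3 (cat.), MeOH/THF 1:1, rt
Reagents that add atoms: none
Why: Methoxide-mediated protodesilylation cleaves only the C(sp)–Si bond and leaves the saturated chain untouched.

Step 3
Reactants: 5 pentacos-1-yne; 6 N-methoxy-N-methylacetamide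
Product: 9 heptacos-3-yn-2-one, via lithium pentacos-1-yn-1-ide 7 (not isolated), via lithium 2-[methoxy(methyl)amino]heptacos-3-yn-2-olate 8 (not isolated)
Conditions: n-BuLi, THF, −40 → 0 °C; then 6, −78 → 0 °C; inverse quench into cold 1 M HCl
Reagents that add atoms: none
Why: Weinreb ketone synthesis, in which the acetylide adds once to give a chelated tetrahedral adduct that collapses to the ynone only on quenching, the acidic inverse quench protonating the released N,O-dimethylhydroxylamine so that it cannot add to the ynone.

Step 4
Reactants: 10 methyl (E)-3-methoxybut-2-enoate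
Product: 12 1,3-dimethoxy-1-(trimethylsilyloxy)buta-1,3-diene (geometry at C1 not defined and irrelevant), via lithium 1,3-dimethoxybuta-1,3-dien-1-olate 11 (not isolated)
Conditions: LDA (commercial solution), THF, −78 °C; then TMSCl, −78 °C → rt; pentane, filtration under Ar, bulb-to-bulb distillation, used fresh
Reagents that add atoms: chlorotrimethylsilane, C[Si](C)(C)Cl
Why: γ-Deprotonation of the vinylogous carbonate-type ester gives the extended dienolate, which chlorotrimethylsilane traps on oxygen to give the vinylketene mixed acetal (standard preparation of this Brassard-type diene).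

Step 5
Reactants: 12 1,3-dimethoxy-1-(trimethylsilyloxy)buta-1,3-diene (2.5 equiv); 9 heptacos-3-yn-2-one
Product: 15 1-(2-hydroxy-4-methoxy-6-tricosylphenyl)ethan-1-one, via 1-[4,6-dimethoxy-2-tricosyl-6-(trimethylsilyloxy)cyclohexa-1,4-dien-1-yl]ethan-1-one 13 (not isolated), via 1-[4-methoxy-2-tricosyl-6-(trimethylsilyloxy)phenyl]ethan-1-one 14 (not isolated)
Conditions: toluene (concentrated), 90 °C, Ar; then 1 M HCl, THF, rt
Reagents that add atoms: none
Why: The electron-rich vinylketene acetal and the ynone should combine in a thermal, strongly asynchronous normal-demand [4+2] cycloaddition, the CH2 terminus of the diene bonding to the chain-bearing β-carbon (ring C3–C2) and the acetal carbon to the acetyl-bearing α-carbon (C6–C1) to give the 1,4-cyclohexadiene 13; 1,4-elimination of methanol across the C6 mixed acetal and C3–H aromatises it to the silyl ether 14, and the acidic work-up frees the phenol. The closest known reaction type is the Diels–Alder/aromatisation of 1,1,3-trioxygenated butadienes with acetylenic ketones and esters to resorcinol derivatives. The single carbocycle is closed intermolecularly by the cycloaddition itself, all six ring atoms coming from the 4π and 2π partners and no separate cyclisation being needed. No stereocentre survives: the sp3 C6 of 13 forms as a racemate and is erased on aromatisation, which is also why the C1 geometry of the diene does not matter. The selectivity required is regiochemical, and it is secured by polarity, the largest HOMO coefficient (diene CH2) pairing with the largest LUMO coefficient (ynone β-carbon), so that the acetyl group ends up between the new hydroxyl and the tricosyl chain. If some adduct loses the silyloxy group instead of methoxy, the resulting C6 methyl ether is the product of the next step, so both pathways converge.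

Step 6
Reactants: 15 1-(2-hydroxy-4-methoxy-6-tricosylphenyl)ethan-1-one
Product: 16 1-(2,4-dimethoxy-6-tricosylphenyl)ethan-1-one
Conditions: MeI (excess), K2CO3, acetone, reflux
Reagents that add atoms: iodomethane, CI
Why: Williamson O-methylation of the only acidic site, the hydrogen bond to the acetyl group being overcome by excess base and iodomethane at reflux.

Step 7
Reactants: 16 1-(2,4-dimethoxy-6-tricosylphenyl)ethan-1-one
Product: 17 2,4-dimethoxy-6-tricosylphenyl acetate
Conditions: mCPBA, TFA (cat.), CH2Cl2, 0 °C → rt, dark
Reagents that add atoms: 3-chloroperoxybenzoic acid (mCPBA), OOC(=O)c1cccc(Cl)c1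
Why: Baeyer–Villiger oxidation in which the electron-rich 2,4-dimethoxy-6-alkylphenyl group migrates in the Criegee adduct far more readily than methyl, so the aryl acetate and not the methyl benzoate should form.

Step 8
Reactants: 17 2,4-dimethoxy-6-tricosylphenyl acetate
Product: 18 2,4-dimethoxy-6-tricosylphenol (CNP0228278.0)
Conditions: K2CO3 (cat.), degassed MeOH/THF, rt, Ar; then AcOH before exposure to air
Reagents that add atoms: none
Why: Base-catalysed transesterification (methanolysis) of the aryl acetate releases the phenol, air being excluded because the electron-rich phenoxide is prone to oxidation.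

**Compound list**
1 | 1-(trimethylsilyl)propyne | CC#C[Si](C)(C)C | starting material
2 | 1-bromodocosane | CCCCCCCCCCCCCCCCCCCCCCBr | starting material
3 | 3-lithio-1-(trimethylsilyl)propyne | [Li]CC#C[Si](C)(C)C | intermediate
4 | trimethyl(pentacos-1-yn-1-yl)silane | CCCCCCCCCCCCCCCCCCCCCCCC#C[Si](C)(C)C | intermediate
5 | pentacos-1-yne | CCCCCCCCCCCCCCCCCCCCCCCC#C | intermediate
6 | N-methoxy-N-methylacetamide | CON(C)C(C)=O | starting material
7 | lithium pentacos-1-yn-1-ide | CCCCCCCCCCCCCCCCCCCCCCCC#C[Li] | intermediate
8 | lithium 2-[methoxy(methyl)amino]heptacos-3-yn-2-olate | CCCCCCCCCCCCCCCCCCCCCCCC#CC(C)(O[Li])N(C)OC | intermediate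
9 | heptacos-3-yn-2-one | CCCCCCCCCCCCCCCCCCCCCCCC#CC(C)=O | intermediate
10 | methyl (E)-3-methoxybut-2-enoate | CO/C(C)=C/C(=O)OC | starting material
11 | lithium 1,3-dimethoxybuta-1,3-dien-1-olate | C=C(OC)C=C(OC)O[Li] | intermediate
12 | 1,3-dimethoxy-1-(trimethylsilyloxy)buta-1,3-diene | C=C(OC)C=C(OC)O[Si](C)(C)C | intermediate
13 | 1-[4,6-dimethoxy-2-tricosyl-6-(trimethylsilyloxy)cyclohexa-1,4-dien-1-yl]ethan-1-one (racemic) | CCCCCCCCCCCCCCCCCCCCCCCC1=C(C(C)=O)C(OC)(O[Si](C)(C)C)C=C(OC)C1 | intermediate
14 | 1-[4-methoxy-2-tricosyl-6-(trimethylsilyloxy)phenyl]ethan-1-one | CCCCCCCCCCCCCCCCCCCCCCCc1cc(OC)cc(O[Si](C)(C)C)c1C(C)=O | intermediate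
15 | 1-(2-hydroxy-4-methoxy-6-tricosylphenyl)ethan-1-one | CCCCCCCCCCCCCCCCCCCCCCCc1cc(OC)cc(O)c1C(C)=O | intermediate
16 | 1-(2,4-dimethoxy-6-tricosylphenyl)ethan-1-one | CCCCCCCCCCCCCCCCCCCCCCCc1cc(OC)cc(OC)c1C(C)=O | intermediate
17 | 2,4-dimethoxy-6-tricosylphenyl acetate | CCCCCCCCCCCCCCCCCCCCCCCc1cc(OC)cc(OC)c1OC(C)=O | intermediate
18 | 2,4-dimethoxy-6-tricosylphenol | CCCCCCCCCCCCCCCCCCCCCCCc1cc(OC)cc(OC)c1O | target

Total step count: 8. Longest linear sequence: 7 steps (steps 1, 2, 3, 5, 6, 7, 8 from 1-bromodocosane); the diene branch (step 4) joins at step 5.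

**Steps most likely to fail**

Step 5. The β-alkyl ynone may cycloadd more slowly than the diene is consumed by desilylation or oligomerisation, or the first C–C bond formation may stop at an open-chain Michael adduct that does not close. The fallback gives up the cycloaddition and builds the acetyl arene by aromatic substitution. It sets out from 2, which is converted with magnesium in THF into docosylmagnesium bromide F1. Copper-catalysed coupling (Li2CuCl4, THF, −20 → 0 °C) with commercial 3,5-dimethoxybenzyl bromide should give 1,3-dimethoxy-5-tricosylbenzene F2. Friedel–Crafts acetylation (AcCl, SnCl4, CH2Cl2, −10 °C) is expected at the position para to one methoxy group and ortho to the chain, the usual site for 5-alkylresorcinol dimethyl ethers, and rejoins the route at 16.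

Step 7. Peracid addition to the doubly ortho-flanked carbonyl may be sluggish, and electrophilic oxidation of the electron-rich ring may compete. The fallback replaces the peracid oxidation by a Hock-type rearrangement and sets out from 16. Reduction with NaBH4 (MeOH/THF) gives 1-(2,4-dimethoxy-6-tricosylphenyl)ethan-1-ol F3. Treatment with aqueous H2O2 and catalytic p-TsOH in THF should form 1-(2,4-dimethoxy-6-tricosylphenyl)ethyl hydroperoxide F4 through the stabilised benzylic cation. Acid-induced aryl migration to oxygen and collapse of the hemiacetal then deliver the phenol directly, returning to the route at 18 and bypassing 17.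

Step 1. The waxy C22 bromide is poorly soluble at low temperature, so the SN2 displacement may stay incomplete, with reaction through the allenyl terminus or E2 elimination taking over on warming. The fallback installs the three carbons as an allyl group and sets out from 2. Coupling with allylmagnesium bromide (cat. Li2CuCl4, THF) gives pentacos-1-ene F5. Bromine in CH2Cl2 at 0 °C gives 1,2-dibromopentacosane F6. Double dehydrobromination with excess NaNH2 (THF/liquid NH3, then water) gives the terminal alkyne, rejoining the route at 5 and skipping 4.

**Further compounds**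
F1 | step 5 | docosylmagnesium bromide | CCCCCCCCCCCCCCCCCCCCCC[Mg]Br
F2 | step 5 | 1,3-dimethoxy-5-tricosylbenzene | CCCCCCCCCCCCCCCCCCCCCCCc1cc(OC)cc(OC)c1
F3 | step 7 | 1-(2,4-dimethoxy-6-tricosylphenyl)ethan-1-ol (racemic) | CCCCCCCCCCCCCCCCCCCCCCCc1cc(OC)cc(OC)c1C(C)O
F4 | step 7 | 1-(2,4-dimethoxy-6-tricosylphenyl)ethyl hydroperoxide (racemic) | CCCCCCCCCCCCCCCCCCCCCCCc1cc(OC)cc(OC)c1C(C)OO
F5 | step 1 | pentacos-1-ene | CCCCCCCCCCCCCCCCCCCCCCCC=C
F6 | step 1 | 1,2-dibromopentacosane (racemic) | CCCCCCCCCCCCCCCCCCCCCCCC(Br)CBr
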